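**Strategy.** The benzoquinone ring (numbered as 2-hydroxy-5-methoxy-3-pentadecyl-1,4-benzoquinone) is cut at C1–C2 and C3–C4, the two bonds that tie the hydroxy- and pentadecyl-bearing alkene C2=C3 to the carbonyl carbons. What remains, C1(=O)–C6H=C5(OMe)–C4(=O), is a maleoyl unit, and C2(OH)=C3(C15H31) is an ynol in disguise. The key step unites a maleoylcobalt metallacycle, made by insertion of cobalt into the C–C bond between the carbonyl groups of 3-methoxycyclobutenedione, with a siloxyalkyne made from ethyl palmitate. Alkyne insertion and reductive elimination close the fully substituted quinone ring at its final oxidation level in one operation. The matched push–pull polarity of the two partners is relied on for the regiochemistry.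

Key step: step 4

Remark: the target has no stereocenter and is treated as the 2-hydroxy-1,4-benzoquinone tautomer.

Step 1
Reactants: 1 dimethyl squarate (3,4-dimethoxycyclobut-3-ene-1,2-dione)
Product: 3 3-methoxycyclobut-3-ene-1,2-dione, via hydroxycyclobutenone 2 (not isolated)
Conditions: LiAlH(OtBu)3, THF, −20 °C; aq. HCl work-up; then conc. HCl (cat.), CH2Cl2, rt
Reagents that add atoms: none
Why: The bulky hydride should add once, 1,2, to one of the two equivalent carbonyl groups, and acid then ionises the allylic hydroxyl group and hydrolyses the resulting oxocarbenium ion with loss of methanol (1,2-reduction followed by allylic transposition and hydrolysis).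

Step 2
Reactants: 3 3-methoxycyclobut-3-ene-1,2-dione
Product: 5 chloro(dimethylglyoxime)(pyridine)maleoylcobalt complex CoCl(py)(dmgH2)[C(O)C(OMe)=CHC(O)], via bis(triphenylphosphine) cobaltacycle 4 (not isolated)
Conditions: ClCo(PPh3)3, benzene, rt; then dimethylglyoxime, pyridine, rt
Reagents that add atoms: ClCo(PPh3)3, Cl[Co-3]([P+](c1ccccc1)(c1ccccc1)c1ccccc1)([P+](c1ccccc1)(c1ccccc1)c1ccccc1)[P+](c1ccccc1)(c1ccccc1)c1ccccc1; dimethylglyoxime, CC(=NO)C(C)=NO; pyridine, c1ccncc1
Why: Monovalent cobalt should insert oxidatively into the strained bond between the two carbonyl carbons (C–C activation of a cyclobutenedione) to give the trivalent cobaltacyclopentenedione, and exchange of the phosphines for dimethylglyoxime and pyridine gives the octahedral, air-stable form that reacts with alkynes under mild Lewis-acid activation.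

Step 3
Reactants: 6 ethyl hexadecanoate (ethyl palmitate)
Product: 8 (heptadec-1-yn-1-yloxy)triisopropylsilane, via lithium ynolate 7 (not isolated)
Conditions: CH2Br2, LiTMP (lithium 2,2,6,6-tetramethylpiperidide), THF, −78 °C; n-BuLi, −78 °C to rt; then TIPSCl, −78 °C to rt
Reagents that add atoms: dibromomethane, BrCBr; triisopropylsilyl chloride, CC(C)[Si](Cl)(C(C)C)C(C)C
Why: Kowalski ester homologation: LiCHBr2 adds to the ester, Br/Li exchange on the dibromo enolate gives a carbenoid that rearranges by 1,2-shift of the pentadecyl group to the ynolate, and the bulky silyl chloride traps it on oxygen, so that the ester carbonyl carbon becomes the future C2 and the CH2Br2 carbon the future C3.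

Step 4
Reactants: 5 maleoylcobalt complex CoCl(py)(dmgH2)[C(O)C(OMe)=CHC(O)]; 8 (heptadec-1-yn-1-yloxy)triisopropylsilane
Product: 10 2-hydroxy-5-methoxy-3-pentadecyl-1,4-benzoquinone, via siloxyquinone 9 (not isolated)
Conditions: CoCl2 (anhydrous, cat.), MeCN, 60 °C; then aq. HF, MeCN, 0 °C to rt
Reagents that add atoms: none
Why: CoCl2 takes up chloride from the trivalent cobalt centre of 5 and frees a site for the alkyne; migratory insertion of 8 into one Co–acyl bond gives a seven-membered acyl(vinyl)cobalt metallacycle, and C–C reductive elimination then forms the second C(=O)–C bond and releases the quinone from monovalent cobalt. This is the known benzoquinone synthesis from maleoylcobalt complexes and alkynes, applied here to a siloxyalkyne. The six-membered carbocycle is closed by reductive elimination at cobalt (a formal [4+2] union of the C1/C6/C5/C4 diacyl unit with the C2–C3 alkyne), so no ionic or pericyclic ring-closure rule applies, and no stereocenter is formed. The step needs one orientation of two unsymmetrical partners, and both are polarised: the acyl carbon next to C–OMe is a plain, electrophilic acyl group while the one next to CH is a donor-stabilised vinylogous ester, and in 8 the pentadecyl-bearing carbon is nucleophilic while the oxygen-bearing carbon is electrophilic once the alkyne is bound to the cationic metal. Matched pairing should therefore join the electrophilic acyl carbon (C4) to the pentadecyl-bearing carbon and the vinylogous acyl carbon (C1) to the oxygen-bearing carbon, giving the 2,5-dioxygenated pattern in which each ring carbonyl is a vinylogous ester. A mild chloride acceptor is used in place of a strong oxophilic Lewis acid so that the siloxyalkyne is not ionised before insertion, and aqueous HF finally cleaves the labile silyl vinylogous ester of 9.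

**Compound list**

1 | dimethyl squarate (3,4-dimethoxycyclobut-3-ene-1,2-dione) | COC1=C(OC)C(=O)C1=O | starting material
2 | 4-hydroxy-2,3-dimethoxycyclobut-2-en-1-one (racemic) | COC1=C(OC)C(O)C1=O | intermediate
3 | 3-methoxycyclobut-3-ene-1,2-dione | COC1=CC(=O)C1=O | intermediate
4 | chlorobis(triphenylphosphine)maleoylcobalt complex CoCl(PPh3)2[C(O)C(OMe)=CHC(O)] (3-methoxy-1-cobaltacyclopent-3-ene-2,5-dione) | COC1=CC(=O)[Co-2](Cl)([P+](c2ccccc2)(c2ccccc2)c2ccccc2)([P+](c2ccccc2)(c2ccccc2)c2ccccc2)C1=O | intermediate
5 | chloro(dimethylglyoxime)(pyridine)maleoylcobalt complex CoCl(py)(dmgH2)[C(O)C(OMe)=CHC(O)] | COC1=CC(=O)[Co-3]2(Cl)([n+]3ccccc3)([N+](O)=C(C)C(C)=[N+]2O)C1=O | intermediate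
6 | ethyl hexadecanoate (ethyl palmitate) | CCCCCCCCCCCCCCCC(=O)OCC | starting material
7 | lithium heptadec-1-yn-1-olate | CCCCCCCCCCCCCCCC#C[O-].[Li+] | intermediate
8 | (heptadec-1-yn-1-yloxy)triisopropylsilane | CCCCCCCCCCCCCCCC#CO[Si](C(C)C)(C(C)C)C(C)C | intermediate
9 | 5-methoxy-3-pentadecyl-2-(triisopropylsilyloxy)cyclohexa-2,5-diene-1,4-dione | CCCCCCCCCCCCCCCC1=C(O[Si](C(C)C)(C(C)C)C(C)C)C(=O)C=C(OC)C1=O | intermediate
10 | 2-hydroxy-5-methoxy-3-pentadecylcyclohexa-2,5-diene-1,4-dione | CCCCCCCCCCCCCCCC1=C(O)C(=O)C=C(OC)C1=O | target

**Step count.** Total: 4 steps. Longest linear sequence: 3 steps (steps 1, 2 and 4); step 3 is the convergent branch.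

**Steps most likely to fail**

Step 4. The siloxyalkyne may be ionised or protodesilylated by the Lewis acid or by the oxime O–H groups before it reaches cobalt. Insertion may also occur in the opposite orientation, which would lead to the 2,6-dioxygenated isomer. The fallback closes the same ring without metal by a photochemical Danheiser benzannulation; it sets out from 8 and comes back at 9. Commercial (E)-4-methoxybut-3-en-2-one would be trifluoroacetylated (LiN(SiMe3)2, CF3CO2CH2CF3, THF, −78 °C) to (E)-1,1,1-trifluoro-6-methoxyhex-5-ene-2,4-dione F1. Detrifluoroacetylative diazo transfer (MsN3, Et3N, H2O, MeCN) should then give (E)-1-diazo-4-methoxybut-3-en-2-one F2. Irradiation of F2 with 8 (300 nm, ClCH2CH2Cl, rt, then 80 °C) should trigger Wolff rearrangement to the methoxy-substituted vinylketene, regiospecific [2+2] cycloaddition with the siloxyalkyne, four-electron ring opening and six-electron electrocyclisation. The product would be 6-methoxy-2-pentadecyl-3-(triisopropylsilyloxy)phenol F3. Fremy's salt, (KSO3)2NO, in buffered aqueous acetone should oxidise F3 at its free para position to 9, and aqueous HF then gives 10 as in step 4.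

Step 3. The 1,2-shift of the bromo carbenoid may be incomplete, so that ketone by-products form on quench, or the ynolate may be silylated on carbon instead of oxygen. The fallback makes the ynolate by oxidation of an acetylide; it sets out from 6 and comes back at 8 through ynolate 7. Reduction with i-Bu2AlH (CH2Cl2, −78 °C) should give hexadecanal F4. Ohira–Bestmann homologation (dimethyl (1-diazo-2-oxopropyl)phosphonate, K2CO3, MeOH) should give heptadec-1-yne F5. Deprotonation (n-BuLi, THF, −78 °C) and oxidation of the lithium acetylide with LiOOtBu (from t-BuOOH and LiN(SiMe3)2) should give 7, which TIPSOTf silylates on oxygen to 8.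

Step 2. The maleoyl unit may be lost by decarbonylation, or the methoxy group may be attacked by pyridine during the ligand exchange. The fallback avoids the exchange; it sets out from 4, collected by filtration instead of being carried on, and comes back at 9. Chloride abstraction with AgBF4 in MeCN should give the cationic bis(acetonitrile) complex [Co(PPh3)2(NCMe)2{C(O)C(OMe)=CHC(O)}]BF4 F6. Its labile nitrile ligands make room for 8 (MeCN, rt to 60 °C), and insertion and reductive elimination should give 9, which aqueous HF converts to 10.

**Further compounds**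

F1 | step 4 | (E)-1,1,1-trifluoro-6-methoxyhex-5-ene-2,4-dione | CO/C=C/C(=O)CC(=O)C(F)(F)F
F2 | step 4 | (E)-1-diazo-4-methoxybut-3-en-2-one | CO/C=C/C(=O)C=[N+]=[N-]
F3 | step 4 | 6-methoxy-2-pentadecyl-3-(triisopropylsilyloxy)phenol | CCCCCCCCCCCCCCCc1c(O)c(OC)ccc1O[Si](C(C)C)(C(C)C)C(C)C
F4 | step 3 | hexadecanal | CCCCCCCCCCCCCCCC=O
F5 | step 3 | heptadec-1-yne | CCCCCCCCCCCCCCCC#C
F6 | step 2 | bis(acetonitrile)bis(triphenylphosphine)maleoylcobalt tetrafluoroborate [Co(PPh3)2(NCMe)2{C(O)C(OMe)=CHC(O)}]BF4 | COC1=CC(=O)[Co-3]([P+](c2ccccc2)(c2ccccc2)c2ccccc2)([P+](c2ccccc2)(c2ccccc2)c2ccccc2)([N+]#CC)([N+]#CC)C1=O.F[B-](F)(F)F
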